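**Retrosynthetic overview**
1. The aryl C–O bond that carries the sulfate is made last, by direct C–H sulfatoxylation para to the free phenol of a catechol aldehyde, so no phenol has to be told apart from another.
2. The catechol aldehyde comes from its diacetate, made by one acid-catalysed bicyclisation of a (2Z,6E)-farnesyl arene: ring A closes first, then ring B. The 2Z alkene puts the arylmethyl group trans to the angular methyl, which is the 9-epi-drimane configuration of the target.
3. The farnesyl arene comes from an sp2–sp3 Suzuki coupling of an aryl pinacol boronate with (2Z,6E)-farnesyl bromide.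
4. The bromide comes from geranylacetone via a β-keto ester, its (E)-enol triflate and a stereoretentive methylation that fixes the 2Z geometry. The boronate comes from 5-bromo-2,3-dihydroxybenzaldehyde.

Assumption: the target is drawn and delivered as the free aryl hydrogen sulfate (kept as its potassium salt until the final acidification), and the (S,S) antipode of the chiral acid in step 9 is taken as the one giving the 5S,10S decalin (drimane numbering); otherwise its mirror image is used.

**Step 1**
Reactants: 1 geranylacetone, (5E)-6,10-dimethylundeca-5,9-dien-2-one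
Product: 2 methyl (6E)-7,11-dimethyl-3-oxododeca-6,10-dienoate
Conditions: NaH, (MeO)2CO, THF, reflux; then 1 M HCl
Reagents that add atoms: dimethyl carbonate, COC(=O)OC
Why: Crossed Claisen condensation at the methyl terminus of the methyl ketone, driven by formation of the stabilised β-keto ester enolate; the E alkene is untouched.

**Step 2**
Reactants: 2 methyl (6E)-7,11-dimethyl-3-oxododeca-6,10-dienoate
Product: 3 methyl (2E,6E)-7,11-dimethyl-3-{[(trifluoromethyl)sulfonyl]oxy}dodeca-2,6,10-trienoate
Conditions: Tf2O, aq Me4NOH, hexanes, 5 °C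
Reagents that add atoms: triflic anhydride, O=S(=O)(OS(=O)(=O)C(F)(F)F)C(F)(F)F
Why: O-Triflation of the β-keto ester enolate; the non-chelating tetramethylammonium ion favours the extended enolate, so the triflate ends up trans to the ester (E) and the carbon chain cis to it.

**Step 3**
Reactants: 3 methyl (2E,6E)-7,11-dimethyl-3-{[(trifluoromethyl)sulfonyl]oxy}dodeca-2,6,10-trienoate
Product: 4 methyl (2Z,6E)-3,7,11-trimethyldodeca-2,6,10-trienoate
Conditions: MeMgBr, Fe(acac)3 (5 mol %), THF–NMP, −30 °C
Reagents that add atoms: methylmagnesium bromide, C[Mg]Br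
Why: Iron-catalysed Kumada-type cross-coupling of an enol triflate with retention of alkene geometry; replacing OTf by CH3 turns the E triflate into the 2Z enoate (chain cis to C1).

**Step 4**
Reactants: 4 methyl (2Z,6E)-3,7,11-trimethyldodeca-2,6,10-trienoate
Product: 5 (2Z,6E)-3,7,11-trimethyldodeca-2,6,10-trien-1-ol
Conditions: i-Bu2AlH (2.2 equiv), CH2Cl2, −78 to 0 °C; Rochelle salt work-up
Reagents that add atoms: none
Why: 1,2-Reduction of the conjugated ester to the allylic alcohol, with no conjugate reduction and no change of either alkene geometry.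

**Step 5**
Reactants: 5 (2Z,6E)-3,7,11-trimethyldodeca-2,6,10-trien-1-ol
Product: 6 (2Z,6E)-1-bromo-3,7,11-trimethyldodeca-2,6,10-triene
Conditions: PBr3 (0.4 equiv), Et2O, −10 °C; used at once
Reagents that add atoms: phosphorus tribromide, BrP(Br)Br
Why: SN2 bromination of the primary allylic alcohol via its phosphite ester at low temperature, which keeps the 2Z geometry and avoids allylic transposition.

**Step 6**
Reactants: 7 5-bromo-2,3-dihydroxybenzaldehyde
Product: 8 5-bromo-3-formyl-1,2-phenylene diacetate
Conditions: Ac2O, pyridine, DMAP (cat.), CH2Cl2, 0 °C to rt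
Reagents that add atoms: acetic anhydride, CC(=O)OC(C)=O
Why: O-Acylation of both phenols; the acetates tolerate the couplings, make the ring electron-poor for the cyclisation and fall off under the mild base of the last step.

**Step 7**
Reactants: 8 5-bromo-3-formyl-1,2-phenylene diacetate
Product: 9 3-formyl-5-(4,4,5,5-tetramethyl-1,3,2-dioxaborolan-2-yl)-1,2-phenylene diacetate
Conditions: B2pin2, PdCl2(dppf) (3 mol %), KOAc, 1,4-dioxane, 85 °C
Reagents that add atoms: bis(pinacolato)diboron, CC1(C)OB(OC1(C)C)B1OC(C)(C)C(C)(C)O1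
Why: Miyaura borylation of the aryl bromide; KOAc is too weak a base to cleave the aryl acetates or to touch the aldehyde.

**Step 8**
Reactants: 6 (2Z,6E)-1-bromo-3,7,11-trimethyldodeca-2,6,10-triene, 9 3-formyl-5-(4,4,5,5-tetramethyl-1,3,2-dioxaborolan-2-yl)-1,2-phenylene diacetate
Product: 10 3-formyl-5-[(2Z,6E)-3,7,11-trimethyldodeca-2,6,10-trien-1-yl]-1,2-phenylene diacetate
Conditions: Pd(PPh3)4 (5 mol %), KF (anhydrous), THF, 50 °C
Reagents that add atoms: none
Why: sp2–sp3 Suzuki–Miyaura coupling through a π-allylpalladium intermediate; reductive elimination at the unsubstituted allyl terminus gives the linear product, and the disubstituted terminus does not undergo syn/anti exchange at this temperature, so the 2Z geometry is kept.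

**Step 9**
Reactants: 10 3-formyl-5-[(2Z,6E)-3,7,11-trimethyldodeca-2,6,10-trien-1-yl]-1,2-phenylene diacetate
Product: 11 3-formyl-5-{[(1R,4aS,8aS)-2,5,5,8a-tetramethyl-1,4,4a,5,6,7,8,8a-octahydronaphthalen-1-yl]methyl}-1,2-phenylene diacetate
Conditions: (S,S)-IDPi Brønsted acid (5 mol %), (CF3)2CHOH–CH2Cl2, −40 to 0 °C
Reagents that add atoms: none
Why: Brønsted-acid-catalysed Stork–Eschenmoser polyene bicyclisation (closest precedent: the confined imidodiphosphorimidate-catalysed cyclisation of homofarnesol), in which the chiral acid protonates the terminal alkene face-selectively (setting C5 and C10 as S, drimane numbering), the 6E alkene gives the trans-decalin through a chair–chair array, anti addition across the 2Z alkene places the arylmethyl group axial and trans to the angular methyl (C9 R), and the C8 cation loses the aligned axial H-7 (the C9–H lies in the nodal plane and the electron-poor arene does not compete) to give the 7,8-alkene.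

**Step 10**
Reactants: 11 3-formyl-5-{[(1R,4aS,8aS)-2,5,5,8a-tetramethyl-1,4,4a,5,6,7,8,8a-octahydronaphthalen-1-yl]methyl}-1,2-phenylene diacetate
Product: 13 2-formyl-3,4-dihydroxy-6-{[(1R,4aS,8aS)-2,5,5,8a-tetramethyl-1,4,4a,5,6,7,8,8a-octahydronaphthalen-1-yl]methyl}phenyl hydrogen sulfate (CNP0018731.3), via free catechol aldehyde 12 (not isolated)
Conditions: K2CO3 (3.5 equiv), H2O–MeCN, argon, rt, 2 h; then K2S2O8 (1.2 equiv), 5 °C to rt, dark, 36 h; then 1 M HCl, 0 °C, extraction with n-BuOH
Reagents that add atoms: potassium peroxydisulfate K2S2O8, [K+].[K+].[O-]S(=O)(=O)OOS(=O)(=O)[O-]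
Why: Proposed new method: a monoanion-gated, para-selective Elbs-type C–H sulfatoxylation of a free catechol. The carbonate/bicarbonate buffer left after acetate hydrolysis ionises the catechol only once (the salicyl OH, pKa about 8); the minor tautomer with the negative charge on the 3-oxygen attacks a peroxide oxygen of S2O8(2−) through its only free para carbon (ortho to CHO, as m-hydroxybenzaldehyde does), and the dienone sulfate re-aromatises, so the sulfate arrives on the new oxygen and no O-selective sulfation is needed. Keeping the pH below about 10.5 and excluding O2 avoids the dianion, which would be oxidised to the o-quinone, and the trisubstituted alkene is inert to unactivated persulfate. The closest known reaction is the Elbs persulfate oxidation of monohydric phenols, which has not been shown for free catechols.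

**Compound list**
1 | geranylacetone, (5E)-6,10-dimethylundeca-5,9-dien-2-one | CC(=O)CC/C=C(\C)CCC=C(C)C | starting material
2 | methyl (6E)-7,11-dimethyl-3-oxododeca-6,10-dienoate | COC(=O)CC(=O)CC/C=C(\C)CCC=C(C)C | intermediate
3 | methyl (2E,6E)-7,11-dimethyl-3-{[(trifluoromethyl)sulfonyl]oxy}dodeca-2,6,10-trienoate | COC(=O)/C=C(/OS(=O)(=O)C(F)(F)F)CC/C=C(\C)CCC=C(C)C | intermediate
4 | methyl (2Z,6E)-3,7,11-trimethyldodeca-2,6,10-trienoate | COC(=O)/C=C(/C)CC/C=C(\C)CCC=C(C)C | intermediate
5 | (2Z,6E)-3,7,11-trimethyldodeca-2,6,10-trien-1-ol | OC/C=C(/C)CC/C=C(\C)CCC=C(C)C | intermediate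
6 | (2Z,6E)-1-bromo-3,7,11-trimethyldodeca-2,6,10-triene | BrC/C=C(/C)CC/C=C(\C)CCC=C(C)C | intermediate
7 | 5-bromo-2,3-dihydroxybenzaldehyde | O=Cc1cc(Br)cc(O)c1O | starting material
8 | 5-bromo-3-formyl-1,2-phenylene diacetate | O=Cc1cc(Br)cc(OC(C)=O)c1OC(C)=O | intermediate
9 | 3-formyl-5-(4,4,5,5-tetramethyl-1,3,2-dioxaborolan-2-yl)-1,2-phenylene diacetate | O=Cc1cc(B2OC(C)(C)C(C)(C)O2)cc(OC(C)=O)c1OC(C)=O | intermediate
10 | 3-formyl-5-[(2Z,6E)-3,7,11-trimethyldodeca-2,6,10-trien-1-yl]-1,2-phenylene diacetate | O=Cc1cc(C/C=C(/C)CC/C=C(\C)CCC=C(C)C)cc(OC(C)=O)c1OC(C)=O | intermediate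
11 | 3-formyl-5-{[(1R,4aS,8aS)-2,5,5,8a-tetramethyl-1,4,4a,5,6,7,8,8a-octahydronaphthalen-1-yl]methyl}-1,2-phenylene diacetate | CC1=CC[C@H]2C(C)(C)CCC[C@]2(C)[C@@H]1Cc1cc(OC(C)=O)c(OC(C)=O)c(C=O)c1 | intermediate
12 | 2,3-dihydroxy-5-{[(1R,4aS,8aS)-2,5,5,8a-tetramethyl-1,4,4a,5,6,7,8,8a-octahydronaphthalen-1-yl]methyl}benzaldehyde | CC1=CC[C@H]2C(C)(C)CCC[C@]2(C)[C@@H]1Cc1cc(O)c(O)c(C=O)c1 | intermediate
13 | 2-formyl-3,4-dihydroxy-6-{[(1R,4aS,8aS)-2,5,5,8a-tetramethyl-1,4,4a,5,6,7,8,8a-octahydronaphthalen-1-yl]methyl}phenyl hydrogen sulfate | CC1=CC[C@H]2C(C)(C)CCC[C@]2(C)[C@@H]1Cc1cc(O)c(O)c(C=O)c1OS(=O)(=O)O | target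

**Count**
Total steps: 10. Longest linear sequence: 8 (steps 1–5, 8, 9, 10).

**Steps most likely to fail**

Step 10 (the proposed new step). The catechol may be oxidised to the o-quinone faster than it is sulfatoxylated, or the hindered para carbon may react too slowly. The fallback uses known chemistry, sets out from 11 and comes back at 13. Hydrolysis of 11 (K2CO3, H2O–MeCN) gives 12, now isolated. TBSCl and imidazole give the bis-silyl ether F1. The aldehyde is masked in the flask as its lithium α-amino alkoxide with LiN(Me)CH2CH2NMe2, and n-BuLi then lithiates the only free position ortho to it. B(OMe)3 followed by N-methylmorpholine N-oxide (chosen to avoid a Dakin reaction) gives the 6-hydroxy aldehyde F2, which has a single free phenol. SO3·pyridine converts it into the protected aryl hydrogen sulfate F3. Bu4NF buffered with AcOH removes both silyl groups, and brief cold acidification gives 13.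

Step 9. The enantioselectivity may be low, the aldehyde may inhibit the acid, or exocyclic and 8,9-alkene isomers may form. The fallback sets out from 10 and comes back at 11. Racemic cyclisation with FSO3H in 2-nitropropane at −78 °C follows the same stereospecific course from the 2Z alkene and gives 11 together with its enantiomer F4. Preparative SFC on a chiral stationary phase then delivers 11.

Step 8. The π-allyl intermediate may scramble the 2Z geometry, give the branched isomer, or lose the acetates. The fallback sets out from 6 and 7 and comes back at 10. MOMCl and i-Pr2NEt convert 7 into 5-bromo-2,3-bis(methoxymethoxy)benzaldehyde F5. Its aldehyde is masked as the lithium α-amino alkoxide, t-BuLi effects bromine–lithium exchange, and CuBr·SMe2 gives the arylcopper. This is alkylated by 6 in a direct SN2 reaction that does not pass through a π-allyl species, giving the farnesylated bis-MOM aldehyde F6. HCl in MeOH at rt gives the farnesylated catechol aldehyde F7, and Ac2O with pyridine gives 10.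

**Further compounds**
F1 | step 10 | 2,3-bis[(tert-butyldimethylsilyl)oxy]-5-{[(1R,4aS,8aS)-2,5,5,8a-tetramethyl-1,4,4a,5,6,7,8,8a-octahydronaphthalen-1-yl]methyl}benzaldehyde | CC1=CC[C@H]2C(C)(C)CCC[C@]2(C)[C@@H]1Cc1cc(O[Si](C)(C)C(C)(C)C)c(O[Si](C)(C)C(C)(C)C)c(C=O)c1
F2 | step 10 | 2,3-bis[(tert-butyldimethylsilyl)oxy]-6-hydroxy-5-{[(1R,4aS,8aS)-2,5,5,8a-tetramethyl-1,4,4a,5,6,7,8,8a-octahydronaphthalen-1-yl]methyl}benzaldehyde | CC1=CC[C@H]2C(C)(C)CCC[C@]2(C)[C@@H]1Cc1cc(O[Si](C)(C)C(C)(C)C)c(O[Si](C)(C)C(C)(C)C)c(C=O)c1O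
F3 | step 10 | 3,4-bis[(tert-butyldimethylsilyl)oxy]-2-formyl-6-{[(1R,4aS,8aS)-2,5,5,8a-tetramethyl-1,4,4a,5,6,7,8,8a-octahydronaphthalen-1-yl]methyl}phenyl hydrogen sulfate | CC1=CC[C@H]2C(C)(C)CCC[C@]2(C)[C@@H]1Cc1cc(O[Si](C)(C)C(C)(C)C)c(O[Si](C)(C)C(C)(C)C)c(C=O)c1OS(=O)(=O)O
F4 | step 9 | 3-formyl-5-{[(1S,4aR,8aR)-2,5,5,8a-tetramethyl-1,4,4a,5,6,7,8,8a-octahydronaphthalen-1-yl]methyl}-1,2-phenylene diacetate | CC1=CC[C@@H]2C(C)(C)CCC[C@@]2(C)[C@H]1Cc1cc(OC(C)=O)c(OC(C)=O)c(C=O)c1
F5 | step 8 | 5-bromo-2,3-bis(methoxymethoxy)benzaldehyde | O=Cc1cc(Br)cc(OCOC)c1OCOC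
F6 | step 8 | 2,3-bis(methoxymethoxy)-5-[(2Z,6E)-3,7,11-trimethyldodeca-2,6,10-trien-1-yl]benzaldehyde | O=Cc1cc(C/C=C(/C)CC/C=C(\C)CCC=C(C)C)cc(OCOC)c1OCOC
F7 | step 8 | 2,3-dihydroxy-5-[(2Z,6E)-3,7,11-trimethyldodeca-2,6,10-trien-1-yl]benzaldehyde | O=Cc1cc(C/C=C(/C)CC/C=C(\C)CCC=C(C)C)cc(O)c1O
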